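Its constants were set for the occasion; no experiment stands behind them.

Per minute the pump added 0.00500 M/min of starting complex, counted on the starting volume, to a stirred flask holding the incoming ligand and the scavenger.

- winter: starting complex 0.10 M (fed, over 20 min); incoming ligand 0.0700 M; scavenger 0.0800 M; time 20 min; the fed solution adds 1.0 times the starting volume
- dawn: starting complex 0.10 M (fed, over 20 min); incoming ligand 0.0700 M; scavenger 0.100 M; time 20 min; the fed solution adds 1.0 times the starting volume

1. part of the starting complex that has reacted at the end, winter
2. part of the starting complex that has reacted at the end, dawn
3. what raising the concentration of scavenger from its lowest to its highest value here does to the part of the starting complex that has reacted (changes below 5 percentage points count as none) (it falls / no change / it rises)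

- complex with one exchanged is meant together with its crystals
- leaving ligand is meant together with its idle adduct
- every charge counts on the volume at the start, and the solution that is fed holds the whole dose
- solid, in amounts per volume of the solution: crystals
- run time (winter): 20 min

    complex with two exchanged + incoming ligand → leaving ligand + complex with three exchanged (k1 = 0.0157 /M/s)
    complex with one exchanged + incoming ligand → leaving ligand + complex with two exchanged (k2 = 0.0214 /M/s)
    starting complex + incoming ligand → leaving ligand + complex with one exchanged (k3 = 0.0149 /M/s)
    complex with three exchanged + incoming ligand → leaving ligand + complex with four exchanged (k4 = 0.0483 /M/s)
    crystals ⇌ complex with one exchanged, rate k5*(cs5 - [complex with one exchanged]) while solid is left; crystals form when [complex with one exchanged] > cs5 (cs5 = 0.089 M, k5 = 0.00900 /s)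
    leaving ligand + incoming ligand ⇌ idle adduct, settled at all times (K6 = 18 /M)
    scavenger + leaving ligand → scavenged by-product (k7 = 1.79 /M/s)

I drew the reacted part of the charge against time.

1. The start. The first exchange is starting complex + incoming ligand → leaving ligand + complex with one exchanged (k3 = 0.0149 /M/s). No starting complex stood in the flask at first, so the curve left zero flat, then bent upward. Its half-life of 11 min in winter, with the incoming ligand as charged, was shorter than the feed time 20 min.

2. The low end. I took the case where nothing is consumed and the ligand is merely thinned by the growing volume. Summing over the feed gives the rate constant of the first exchange times c(incoming ligand) times the feed time times 0.307. I call this the unchecked yield, the part of the charge reacted if neither partner is used up: 38.4%.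

3. The high end. The incoming ligand is the limiting reagent: each reacted complex takes at least one ligand, so the ceiling is c(incoming ligand) over the charge of starting complex, 70.0%. For the same reason complex with one exchanged cannot reach its solubility, and I dropped the crystals.

4. The join. I added reciprocals, as for two resistances in parallel, which puts the result under the smaller of the two. At 10.0 min the unchecked yield was 11.8%, which joins to 10.1%. At the end of the feed, where the run stops with the curve still climbing, winter joins to 24.8% and dawn to 24.8%.

5. The scavenger stands in neither end. Winter's charge already exceeded the ligand charge, and free leaving ligand there had a half-life of 0.081 min, far shorter than the feed. So for the trend I wrote no change.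

The forecast gave 23.7% for winter, 23.8% for dawn and no change, holding that “Both scavenger charges exceed the leaving ligand released”.

The simulation gave 23.5% in winter and 23.6% at dawn, with no change as the trend, a shift of 0.016 percentage points. My winter join stood 1.3 points above it. At the end of winter 5.11% of the charge stood as complex with two exchanged, so some ligand had gone into second exchanges. Winter reached 61.2% of its unchecked yield.

A neighbour flask, like winter but with 0.28 M of incoming ligand, has an unchecked yield of 154%. With 2.80 equiv of ligand the ceiling is the whole charge, so the join gives 60.6%. The flask gave 56.0%.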